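**Plan**
- Ring B carries oxygens on C4 and C6, a carbon substituent on C2 and the ring A aryloxy group on C1. Retrosynthetically it is de-aromatised to a cyclohexane-1,3-dione and cut at C2–C3 and C4–C5 into an α-aryloxy enone (C5, C6, C1, C2) and a malonate (C3, C4).
- Before that, the CH2OH group is traced to an acetal-masked aldehyde and the prenyl ether to a ring B phenol. The enone is cut at C1=C2 (Horner–Wadsworth–Emmons) and at the ring A oxygen–C1 bond (carbenoid O–H insertion), so the hindered diaryl ether is never made by aryl–oxygen coupling.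
- Forward: ring A is bought and its phenol oxygen is attached to the future C1. The enone is formed, ring B is annulated, decarboxylated, converted into the C4 methyl enol ether and aromatised. The C6 oxygen is then prenylated, the acetal hydrolysed and the aldehyde reduced.
- Stereochemistry: the target has no stereocentre. The two centres created in the annulation are racemic and vanish on aromatisation, and the prenyl alkene comes intact from prenyl bromide.

Key step: step 3

Remark on the chemistry: ring B atoms are numbered C1 (aryloxy carbon), C2 (carbon bearing the one-carbon substituent), C3, C4 (methoxy carbon), C5, C6 (prenyloxy carbon). All chiral intermediates are racemic and drawn as one enantiomer. The ring A phenol is left unprotected on purpose; it is assumed that its phenoxide form shields the neighbouring methyl ester under basic conditions.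

Step 1
Reactants: 1 methyl 2,6-dihydroxy-4-methylbenzoate; 2 dimethyl (1-diazo-2-oxopropyl)phosphonate
Product: 3 methyl 2-{[1-(dimethoxyphosphoryl)-2-oxopropyl]oxy}-6-hydroxy-4-methylbenzoate (racemic)
Conditions: Rh2(OAc)4 (1 mol%), toluene, 80 °C, slow addition of 2 to 1 (1.5 equiv)
Reagents that add atoms: none
Why: Rh2(OAc)4 converts the acceptor-substituted diazo compound into a rhodium carbenoid that inserts into the phenolic O–H bond (carbenoid O–H insertion), and the excess of symmetrical 1 together with the chelation of the remaining hydroxyl to the ester should limit double insertion.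

Step 2
Reactants: 3 methyl 2-{[1-(dimethoxyphosphoryl)-2-oxopropyl]oxy}-6-hydroxy-4-methylbenzoate; 4 2,2-dimethoxyacetaldehyde
Product: 5 methyl 2-{[(3Z)-5,5-dimethoxy-2-oxopent-3-en-3-yl]oxy}-6-hydroxy-4-methylbenzoate
Conditions: 4 (60 wt% in H2O, 1.5 equiv), K2CO3 (2.5 equiv), THF/H2O, 0 °C to rt
Reagents that add atoms: none
Why: Horner–Wadsworth–Emmons olefination of the doubly stabilised phosphonate anion with a reactive, non-enolisable aldehyde places the new C=C bond unambiguously at the oxygen-bearing carbon; the (Z)-isomer (acetal trans to acetyl) is expected to predominate, and the alkene geometry is lost in step 3 in any case.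

Step 3
Reactants: 5 methyl 2-{[(3Z)-5,5-dimethoxy-2-oxopent-3-en-3-yl]oxy}-6-hydroxy-4-methylbenzoate; 6 diallyl malonate
Product: 8 allyl rac-(5,6-trans)-6-(dimethoxymethyl)-2-hydroxy-5-[3-hydroxy-2-(methoxycarbonyl)-5-methylphenoxy]-4-oxocyclohex-1-ene-1-carboxylate, via Michael adduct 7 (not isolated)
Conditions: NaH (2.3 equiv), 6 (1.2 equiv), THF, 0 °C; add 5; rt to 60 °C; then cold 1 M HCl to pH 3
Reagents that add atoms: none
Why: The sodium enolate of 6 adds in a Michael fashion to the β-carbon of enone 5 (C2–C3 bond); proton transfer relays the charge from the α-aryloxy enolate through the malonate to the methyl ketone, whose enolate attacks one allyl ester in a Claisen (Dieckmann-type) condensation (C4–C5 bond) with loss of allyl oxide, and deprotonation of the cyclic tricarbonyl product makes the sequence irreversible. The closest known reaction type is the Michael–Claisen synthesis of cyclohexane-1,3-diones from enones and malonates, as used for dimedone and 5-alkylresorcinols. Ring B closes in a 6-(enolexo)-exo-trig mode. The two new stereocentres (C1 and C2) are set under thermodynamic control, because C1 is epimerisable next to the C6 carbonyl, which should place the aryloxy and dimethoxymethyl groups trans; the product is racemic and both centres disappear on aromatisation. The step needs chemoselectivity for the malonate ester over the ring A methyl ester: the latter is flanked by two ortho substituents and deactivated by the adjacent phenoxide, and a five-membered closure onto it would give a non-enolisable β-diketone that cannot be held as a stabilised enolate, so the six-membered path is the thermodynamic sink. Conjugate rather than carbonyl addition is secured by the soft, stabilised malonate nucleophile.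

Step 4
Reactants: 8 allyl rac-(5,6-trans)-6-(dimethoxymethyl)-2-hydroxy-5-[3-hydroxy-2-(methoxycarbonyl)-5-methylphenoxy]-4-oxocyclohex-1-ene-1-carboxylate
Product: 10 methyl 2-{[rac-(1,6-trans)-6-(dimethoxymethyl)-2,4-dioxocyclohexyl]oxy}-6-hydroxy-4-methylbenzoate, via carboxylic acid 9 (not isolated)
Conditions: Pd(PPh3)4 (5 mol%), morpholine (10 equiv), THF, rt; then aq. citric acid (pH 4), EtOAc, 40 °C
Reagents that add atoms: none
Why: Zerovalent palladium ionises the allyl ester to a π-allylpalladium carboxylate (Tsuji–Trost deallylation), morpholine captures the allyl group, and the freed vinylogous β-keto acid loses CO2 on mild acidification; the methyl ester, aryl ether and acetal are inert, and any acetal lost here is re-formed in step 5.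

Step 5
Reactants: 10 methyl 2-{[rac-(1,6-trans)-6-(dimethoxymethyl)-2,4-dioxocyclohexyl]oxy}-6-hydroxy-4-methylbenzoate
Product: 11 methyl 2-{[rac-(1,6-trans)-6-(dimethoxymethyl)-4-methoxy-2-oxocyclohex-3-en-1-yl]oxy}-6-hydroxy-4-methylbenzoate
Conditions: HC(OMe)3 (3 equiv), TsOH·H2O (5 mol%), MeOH, rt
Reagents that add atoms: methanol, CO; trimethyl orthoformate, COC(OC)OC
Why: Acid-catalysed enol etherification of a cyclic 1,3-dione (vinylogous esterification) should place the methoxy group at C4, whose carbonyl is flanked by the unsubstituted C3 methylene, rather than at C6 next to the substituted C1; the orthoformate removes water and keeps the acetal as the dimethyl acetal, and phenols are not etherified under these conditions.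

Step 6
Reactants: 11 methyl 2-{[rac-(1,6-trans)-6-(dimethoxymethyl)-4-methoxy-2-oxocyclohex-3-en-1-yl]oxy}-6-hydroxy-4-methylbenzoate
Product: 13 methyl 2-[2-(dimethoxymethyl)-6-hydroxy-4-methoxyphenoxy]-6-hydroxy-4-methylbenzoate, via selenide 12 (not isolated)
Conditions: LiN(iPr)2 (2.3 equiv), THF, −78 °C; PhSeBr (1.2 equiv), −78 °C; then pyridine, 30% H2O2, 0 °C to rt
Reagents that add atoms: none
Why: After the first equivalent of base has formed the ring A phenoxide, kinetic α'-deprotonation of the vinylogous ester at C1, selenenylation anti to the C2 substituent and syn-elimination of the selenoxide towards C2–H give a cross-conjugated dienone that tautomerises to the phenol (selenoxide elimination, the standard aromatisation of 3-alkoxycyclohexenones to resorcinol monoethers).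

Step 7
Reactants: 13 methyl 2-[2-(dimethoxymethyl)-6-hydroxy-4-methoxyphenoxy]-6-hydroxy-4-methylbenzoate; 14 prenyl bromide (1-bromo-3-methylbut-2-ene)
Product: 15 methyl 2-{2-(dimethoxymethyl)-4-methoxy-6-[(3-methylbut-2-en-1-yl)oxy]phenoxy}-6-hydroxy-4-methylbenzoate
Conditions: 14 (1.1 equiv), K2CO3 (1.5 equiv), acetone, rt to 40 °C
Reagents that add atoms: none
Why: Williamson etherification in which the ring B phenol, free of hydrogen bonding, should be O-alkylated while the ring A phenol, chelated to its ester carbonyl and far less nucleophilic, is left alone.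

Step 8
Reactants: 15 methyl 2-{2-(dimethoxymethyl)-4-methoxy-6-[(3-methylbut-2-en-1-yl)oxy]phenoxy}-6-hydroxy-4-methylbenzoate
Product: 16 methyl 2-{2-formyl-4-methoxy-6-[(3-methylbut-2-en-1-yl)oxy]phenoxy}-6-hydroxy-4-methylbenzoate
Conditions: PPTS (10 mol%), acetone/H2O (9:1), rt
Reagents that add atoms: water, O
Why: Acid-catalysed hydrolysis of a benzaldehyde dimethyl acetal is fast under buffered conditions that should leave the aryl prenyl ether and the methyl ester untouched.

Step 9
Reactants: 16 methyl 2-{2-formyl-4-methoxy-6-[(3-methylbut-2-en-1-yl)oxy]phenoxy}-6-hydroxy-4-methylbenzoate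
Product: 17 methyl 2-hydroxy-6-{2-(hydroxymethyl)-4-methoxy-6-[(3-methylbut-2-en-1-yl)oxy]phenoxy}-4-methylbenzoate (CNP0532721.0)
Conditions: NaBH4, MeOH, 0 °C
Reagents that add atoms: none
Why: Chemoselective borohydride reduction of the aryl aldehyde to the benzylic alcohol; the hindered, hydrogen-bonded methyl benzoate and the trisubstituted alkene are not reduced.

**Compound list**
1 | methyl 2,6-dihydroxy-4-methylbenzoate | COC(=O)c1c(O)cc(C)cc1O | starting material
2 | dimethyl (1-diazo-2-oxopropyl)phosphonate | CC(=O)C(=[N+]=[N-])P(=O)(OC)OC | starting material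
3 | methyl 2-{[1-(dimethoxyphosphoryl)-2-oxopropyl]oxy}-6-hydroxy-4-methylbenzoate (racemic) | CC(=O)C(Oc1cc(C)cc(O)c1C(=O)OC)P(=O)(OC)OC | intermediate
4 | 2,2-dimethoxyacetaldehyde | COC(OC)C=O | starting material
5 | methyl 2-{[(3Z)-5,5-dimethoxy-2-oxopent-3-en-3-yl]oxy}-6-hydroxy-4-methylbenzoate | CC(=O)/C(Oc1cc(C)cc(O)c1C(=O)OC)=C/C(OC)OC | intermediate
6 | diallyl malonate | C=CCOC(=O)CC(=O)OCC=C | starting material
7 | diallyl 2-{3-[3-hydroxy-2-(methoxycarbonyl)-5-methylphenoxy]-1,1-dimethoxy-4-oxopentan-2-yl}malonate (racemic mixture of diastereomers, present as its sodium salt) | C=CCOC(=O)C(C(=O)OCC=C)C(C(OC)OC)C(Oc1cc(C)cc(O)c1C(=O)OC)C(C)=O | intermediate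
8 | allyl rac-(5,6-trans)-6-(dimethoxymethyl)-2-hydroxy-5-[3-hydroxy-2-(methoxycarbonyl)-5-methylphenoxy]-4-oxocyclohex-1-ene-1-carboxylate (one enol tautomer drawn) | C=CCOC(=O)C1=C(O)CC(=O)[C@H](Oc2cc(C)cc(O)c2C(=O)OC)[C@H]1C(OC)OC | intermediate
9 | rac-(5,6-trans)-6-(dimethoxymethyl)-2-hydroxy-5-[3-hydroxy-2-(methoxycarbonyl)-5-methylphenoxy]-4-oxocyclohex-1-ene-1-carboxylic acid | OC(=O)C1=C(O)CC(=O)[C@H](Oc2cc(C)cc(O)c2C(=O)OC)[C@H]1C(OC)OC | intermediate
10 | methyl 2-{[rac-(1,6-trans)-6-(dimethoxymethyl)-2,4-dioxocyclohexyl]oxy}-6-hydroxy-4-methylbenzoate | O=C1CC(=O)[C@H](Oc2cc(C)cc(O)c2C(=O)OC)[C@@H](C(OC)OC)C1 | intermediate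
11 | methyl 2-{[rac-(1,6-trans)-6-(dimethoxymethyl)-4-methoxy-2-oxocyclohex-3-en-1-yl]oxy}-6-hydroxy-4-methylbenzoate | COC1=CC(=O)[C@H](Oc2cc(C)cc(O)c2C(=O)OC)[C@@H](C(OC)OC)C1 | intermediate
12 | methyl 2-{[rac-6-(dimethoxymethyl)-4-methoxy-2-oxo-1-(phenylselanyl)cyclohex-3-en-1-yl]oxy}-6-hydroxy-4-methylbenzoate (selenium trans to the dimethoxymethyl group) | COC1=CC(=O)[C@](Oc2cc(C)cc(O)c2C(=O)OC)([Se]c2ccccc2)[C@@H](C(OC)OC)C1 | intermediate
13 | methyl 2-[2-(dimethoxymethyl)-6-hydroxy-4-methoxyphenoxy]-6-hydroxy-4-methylbenzoate | COC(=O)c1c(O)cc(C)cc1Oc1c(C(OC)OC)cc(OC)cc1O | intermediate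
14 | prenyl bromide (1-bromo-3-methylbut-2-ene) | CC(C)=CCBr | starting material
15 | methyl 2-{2-(dimethoxymethyl)-4-methoxy-6-[(3-methylbut-2-en-1-yl)oxy]phenoxy}-6-hydroxy-4-methylbenzoate | COC(=O)c1c(O)cc(C)cc1Oc1c(C(OC)OC)cc(OC)cc1OCC=C(C)C | intermediate
16 | methyl 2-{2-formyl-4-methoxy-6-[(3-methylbut-2-en-1-yl)oxy]phenoxy}-6-hydroxy-4-methylbenzoate | COC(=O)c1c(O)cc(C)cc1Oc1c(C=O)cc(OC)cc1OCC=C(C)C | intermediate
17 | methyl 2-hydroxy-6-{2-(hydroxymethyl)-4-methoxy-6-[(3-methylbut-2-en-1-yl)oxy]phenoxy}-4-methylbenzoate (CNP0532721.0) | COC(=O)c1c(O)cc(C)cc1Oc1c(CO)cc(OC)cc1OCC=C(C)C | target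

**Step count**
Total steps: 9. Longest linear sequence: 9 steps (1 to 17).

**Steps most likely to fail**

Step 3. The conjugate addition may be slow, because the α-aryloxy group donates into the enone and the β-carbon is substituted. Prolonged heating in base then gives time for retro-reactions or for closure of the α-aryloxy enolate onto the ring A ester. The fallback reverses the polarity of the conjugate addition; it sets out from 1, 4 and 6 and comes back at 8. Compound 1 is mono-alkylated with chloroacetone (K2CO3, cat. KI, acetone) to methyl 2-hydroxy-4-methyl-6-(2-oxopropoxy)benzoate F1. Separately, 6 is condensed with anhydrous 4 (piperidinium acetate, toluene, water removal; Knoevenagel) to diallyl 2-(2,2-dimethoxyethylidene)malonate F2. Pyrrolidine-catalysed enamine Michael addition of F1 through its oxygen-bearing α-carbon to the strongly electrophilic F2 should give 7, now isolated. A separate Claisen closure (KOtBu, THF, 0 °C) then gives 8.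

Step 5. Methanol may add to both carbonyl groups of the unsymmetrical dione, so the methyl ether partly ends up on the oxygen meant for the prenyl group. The fallback differentiates the two oxygens at the aromatic stage by size; it sets out from 10 and comes back at 15.
- 10 is brominated between the carbonyls (N-bromosuccinimide, CH2Cl2, 0 °C) to methyl 2-{[rac-3-bromo-6-(dimethoxymethyl)-2,4-dioxocyclohexyl]oxy}-6-hydroxy-4-methylbenzoate F3.
- Dehydrobromination (LiBr, Li2CO3, DMF, 90 °C) gives methyl 2-[2-(dimethoxymethyl)-4,6-dihydroxyphenoxy]-6-hydroxy-4-methylbenzoate F4.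
- The unhindered C4 hydroxyl is silylated (iPr3SiCl, imidazole, DMF, 0 °C) to methyl 2-{2-(dimethoxymethyl)-6-hydroxy-4-[(triisopropylsilyl)oxy]phenoxy}-6-hydroxy-4-methylbenzoate F5.
- Prenylation with 14 (K2CO3, acetone) gives methyl 2-{2-(dimethoxymethyl)-6-[(3-methylbut-2-en-1-yl)oxy]-4-[(triisopropylsilyl)oxy]phenoxy}-6-hydroxy-4-methylbenzoate F6.
- Desilylation (Bu4NF, THF, 0 °C) gives methyl 2-{2-(dimethoxymethyl)-4-hydroxy-6-[(3-methylbut-2-en-1-yl)oxy]phenoxy}-6-hydroxy-4-methylbenzoate F7.
- Methylation of the non-chelated phenol (MeI, K2CO3, acetone) gives 15.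

Step 6. The α'-lithium enolate sits next to the aryloxy group and may close onto the ring A ester before it is trapped. Deprotonation may also occur at the γ-position, and selenenylation on the wrong face would leave the selenoxide without a syn hydrogen. The fallback replaces C-selenenylation by O-silylation and a palladium-mediated dehydrogenation; it sets out from 11 and comes back at 13. Treatment of 11 with LiN(iPr)2 in the presence of Me3SiCl (internal quench, THF, −78 °C) gives methyl 2-{[6-(dimethoxymethyl)-4-methoxy-2-[(trimethylsilyl)oxy]cyclohexa-1,3-dien-1-yl]oxy}-4-methyl-6-[(trimethylsilyl)oxy]benzoate F8. Saegusa–Ito oxidation with Pd(OAc)2 (MeCN, rt) and tautomerisation of the dienone, followed by K2CO3/MeOH to remove the aryl silyl ether, should give 13.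

**Further compounds**
F1 | step 3 | methyl 2-hydroxy-4-methyl-6-(2-oxopropoxy)benzoate | CC(=O)COc1cc(C)cc(O)c1C(=O)OC
F2 | step 3 | diallyl 2-(2,2-dimethoxyethylidene)malonate | C=CCOC(=O)C(=CC(OC)OC)C(=O)OCC=C
F3 | step 5 | methyl 2-{[rac-3-bromo-6-(dimethoxymethyl)-2,4-dioxocyclohexyl]oxy}-6-hydroxy-4-methylbenzoate | O=C1C(Br)C(=O)[C@H](Oc2cc(C)cc(O)c2C(=O)OC)[C@@H](C(OC)OC)C1
F4 | step 5 | methyl 2-[2-(dimethoxymethyl)-4,6-dihydroxyphenoxy]-6-hydroxy-4-methylbenzoate | COC(=O)c1c(O)cc(C)cc1Oc1c(C(OC)OC)cc(O)cc1O
F5 | step 5 | methyl 2-{2-(dimethoxymethyl)-6-hydroxy-4-[(triisopropylsilyl)oxy]phenoxy}-6-hydroxy-4-methylbenzoate | COC(=O)c1c(O)cc(C)cc1Oc1c(C(OC)OC)cc(O[Si](C(C)C)(C(C)C)C(C)C)cc1O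
F6 | step 5 | methyl 2-{2-(dimethoxymethyl)-6-[(3-methylbut-2-en-1-yl)oxy]-4-[(triisopropylsilyl)oxy]phenoxy}-6-hydroxy-4-methylbenzoate | COC(=O)c1c(O)cc(C)cc1Oc1c(C(OC)OC)cc(O[Si](C(C)C)(C(C)C)C(C)C)cc1OCC=C(C)C
F7 | step 5 | methyl 2-{2-(dimethoxymethyl)-4-hydroxy-6-[(3-methylbut-2-en-1-yl)oxy]phenoxy}-6-hydroxy-4-methylbenzoate | COC(=O)c1c(O)cc(C)cc1Oc1c(C(OC)OC)cc(O)cc1OCC=C(C)C
F8 | step 6 | methyl 2-{[6-(dimethoxymethyl)-4-methoxy-2-[(trimethylsilyl)oxy]cyclohexa-1,3-dien-1-yl]oxy}-4-methyl-6-[(trimethylsilyl)oxy]benzoate (racemic) | COC1=CC(O[Si](C)(C)C)=C(Oc2cc(C)cc(O[Si](C)(C)C)c2C(=O)OC)C(C(OC)OC)C1
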